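The constants used here were drawn at random within sensible limits; the rest is arithmetic.

The reagent is taken by the substrate and by the first, double and triple products, and I set this flask beside a neighbour holding 4.0 mM of substrate in place of 10 mM.

    substrate + reagent → first product + released group (k1 = 0.582 /M/s)
    reagent + first product → double product + released group (k2 = 0.820 /M/s)
    reagent + double product → triple product + released group (k3 = 1.34 /M/s)
    reagent + triple product → tetra adduct + released group (k4 = 0.0504 /M/s)
    first product + released group → side product (k5 = 0.646 /M/s)
    2 reagent → homo dimer (k6 = 0.162 /M/s)

substrate 10 mM; reagent 13.0 mM; time 50 min

- why nothing more happens at 50 min, or that something still does (it is still moving / all of the substrate has reacted / forward and back rates have come level / the reagent has run out first)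
- how much of the substrate has reacted by 50 min
- how much side product there is at 50 min, in percent of the substrate charged
- how much triple product there is at 50 min, in percent of the substrate charged

- where a step has two of a species, its rate is k times that concentration squared, and two are used at each turn
- the reaction counts as stopped when no species that holds the substrate changes by six tenths of a point or more over the second half of the time
- run time (flask): 50 min

I counted lifetimes. With the reagent as charged, the substrate has a lifetime of 2.20 min by the first step. As a simplification, I let the reagent meet a pool of substrate, first product and double product, and I counted that pool as the substrate charge throughout. I gave that pool the middle constant, 0.820 /M/s, so the reagent's lifetime is 2.03 min. That is far shorter than the run, which holds 24.6 such lifetimes, so I expected the reagent, as limiting reagent, to end this flask before the clock did.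

A reagent decaying this way gives the substrate the exposure of the reagent's full charge held for one reagent lifetime. So I defined the reach as the number of substrate lifetimes that one reagent lifetime lasts, 0.923, and the fraction of substrate left as e to the minus the reach. By this count, this flask had 60.3 % of its substrate reacted. The count is crude: it sets aside the homo dimer and the side step, and I did not reckon the split between side product and triple product.

The neighbour has a smaller pool and the same substrate lifetime, so I expected its reagent to last longer and its substrate to go further.

The forecast also said the reagent has run out first, with “a good third of the substrate is stranded”, and its conversion stands above mine.

| Flask at the asked time | Forecast | Simulation |
|---|---|---|
| Substrate reacted | 61 % | 62.3 % |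
| Side product | 37 % | 39.8 % |
| Triple product | 16 % | 13.6 % |

The simulation's answer for this flask was that the reagent has run out first, and the flask held 38 % of its substrate beside 0 % of its reagent. Left for 500 min, this flask read 62.3 % reacted and 13.6 % triple product. For the neighbour, the reagent lifetime becomes 5.08 min and the reach 2.31, which gives 90.1 % reacted. The neighbour read 89.2 % reacted, with 38.8 % triple product.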